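**Plan**
- Feature: in rings A and C the nine carbons C8a–C8–C7–C6–C5–C4a–C4–C3–C2 form one unbranched chain with oxygen on alternate carbons (C8a, C7, C5, C4, C2), the mark of an acetate-type poly-β-carbonyl chain. The 3-oxygen and the 6- and 8-methoxy groups are the only additions.
- Retrosynthesis: remove the benzyl groups and the 7-O-methyl, cut the C6–O and C8–O bonds (back to C–Br, then C–H), then cut C4a–C8a and O1–C2 so that rings A and C unfold into a tetraketo ester masked as a 2-pyranone. Finally cut C2–C3 and C4–C4a as two Claisen acylations.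
- Forward: the chain is joined at C4–C4a (triacetic acid lactone dianion plus methyl benzyloxyacetate), then at C2–C3 (trianion plus benzylated methyl gentisate, which brings in ring B). One operation then closes ring A (Claisen) and ring C (cyclodehydration). Ring A is finished by dibromination, methoxylation and 7-O-methylation, and hydrogenolysis frees the 3-, 2′- and 5′-hydroxyls.
- Stereochemistry: the target has no stereocentre. The single sp3 methine of the open-chain intermediates is racemic and enolisable and becomes C3 of the chromenone.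

Key step: step 4

Assumption: the poly-β-carbonyl intermediates are drawn as keto (or 4-hydroxypyranone) tautomers although they should exist largely as enols or metal chelates; methyl 2,5-dihydroxybenzoate is taken as the commercial form of gentisic acid.

**Step 1**
Reactants: 1 4-hydroxy-6-methyl-2H-pyran-2-one (triacetic acid lactone); 2 methyl 2-(benzyloxy)acetate
Product: 3 6-[3-(benzyloxy)-2-oxopropyl]-4-hydroxy-2H-pyran-2-one
Conditions: 1 (2.2 equiv), LiN(iPr)2 (4.5 equiv), THF, −78 → −20 °C; then 2 (1.0 equiv), −78 → 0 °C; 1 M HCl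
Reagents that add atoms: none
Why: Claisen-type acylation of the triacetic acid lactone dianion, which should react at its most basic site, the 6-methyl carbanion, with the ester carbonyl of 2; the second equivalent of dianion deprotonates the doubly activated methylene of the product, which prevents over-addition, and no stereocentre is formed.

**Step 2**
Reactants: 4 methyl 2,5-dihydroxybenzoate
Product: 5 methyl 2,5-bis(benzyloxy)benzoate
Conditions: BnBr (2.5 equiv), K2CO3 (3 equiv), DMF, 60 °C
Reagents that add atoms: benzyl bromide, BrCc1ccccc1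
Why: Williamson ether synthesis on both phenoxides; the hydrogen-bonded 2-hydroxyl is slower but should be alkylated at 60 °C in DMF, and the methyl ester is untouched.

**Step 3**
Reactants: 3 6-[3-(benzyloxy)-2-oxopropyl]-4-hydroxy-2H-pyran-2-one; 5 methyl 2,5-bis(benzyloxy)benzoate
Product: 6 6-{3-(benzyloxy)-4-[2,5-bis(benzyloxy)phenyl]-2,4-dioxobutyl}-4-hydroxy-2H-pyran-2-one (racemic)
Conditions: 3, LiN(iPr)2 (4.2 equiv), THF, −78 → 0 °C; then 5 (1.1 equiv), 0 °C → rt; 1 M HCl
Reagents that add atoms: none
Why: terminal C-acylation of a β-dicarbonyl polyanion (Claisen condensation), in which the trianion of 3 should react at its last-formed and most basic carbanion, the benzyloxy-bearing α′ carbon, with the non-enolisable aryl ester 5, the fourth equivalent of base driving the condensation by deprotonating the new β-diketone; the new methine is racemic and enolisable.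

**Step 4**
Reactants: 6 6-{3-(benzyloxy)-4-[2,5-bis(benzyloxy)phenyl]-2,4-dioxobutyl}-4-hydroxy-2H-pyran-2-one
Product: 9 3-(benzyloxy)-2-[2,5-bis(benzyloxy)phenyl]-5,7-dihydroxy-4H-chromen-4-one, via open-chain tetraketo ester 7 (not isolated), via acylphloroglucinol diketone 8 (not isolated)
Conditions: Mg(OMe)2 (6 equiv), MeOH, reflux; 1 M HCl, EtOAc extraction; then TsOH·H2O (cat.), AcOH, 70 °C
Reagents that add atoms: none
Why: Methoxide from Mg(OMe)2 should open the lactone to the magnesium-chelated tetraketo ester 7, whose nonanoate C-6 methylene (future C4a), acidified by two flanking carbonyls, adds to the ester carbon C-1 (future C8a) and expels methoxide, and enolisation of the resulting cyclohexanetrione gives the aromatic ring A of 8. This is the known Claisen-type ring transformation of 4-hydroxy-6-(2-oxoalkyl)-2-pyranones, which are masked triketo esters, into acylphloroglucinols, the laboratory counterpart of the chalcone synthase fold. Ring A closes in a 6-exo-trig Claisen (Dieckmann-type) mode that forms C4a–C8a, and ring C then closes under acid by 6-exo-trig addition of an ortho hydroxyl to the aryl ketone carbon (O1–C2) followed by loss of water, as in the last stage of a Baker–Venkataraman flavone synthesis. No stereocentre is created, and the labile benzyloxy-bearing methine of 6 to 8 becomes the sp2 carbon C3. The step needs the Claisen closure to outrun the aldol closures (nonanoate C-2 onto the C-7 carbonyl, C-4 onto the C-9 carbonyl) and retro-Claisen cleavage: magnesium holds the 1,3-dicarbonyl units as chelated enolates that are poor electrophiles, the terminal ester cannot be masked in this way, and the C-7 and C-9 carbonyls are further shielded by the branched benzyloxy carbon and the ortho-benzyloxyaryl group. Because the phloroglucinol ring of 8 is symmetric about its acyl group, either ortho hydroxyl gives the same 9, and the ring B oxygens are capped as benzyl ethers so they cannot compete.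

**Step 5**
Reactants: 9 3-(benzyloxy)-2-[2,5-bis(benzyloxy)phenyl]-5,7-dihydroxy-4H-chromen-4-one
Product: 10 3-(benzyloxy)-2-[2,5-bis(benzyloxy)phenyl]-6,8-dibromo-5,7-dihydroxy-4H-chromen-4-one
Conditions: NBS (2.05 equiv), DMF, 0 °C → rt
Reagents that add atoms: N-bromosuccinimide, O=C1CCC(=O)N1Br
Why: electrophilic aromatic bromination, in which C6 and C8 are the only free positions of the doubly hydroxylated ring A and each lies ortho or para to both free hydroxyls, whereas ring B carries only ether oxygens and the deactivating chromenone.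

**Step 6**
Reactants: 10 3-(benzyloxy)-2-[2,5-bis(benzyloxy)phenyl]-6,8-dibromo-5,7-dihydroxy-4H-chromen-4-one
Product: 11 3-(benzyloxy)-2-[2,5-bis(benzyloxy)phenyl]-5,7-dihydroxy-6,8-dimethoxy-4H-chromen-4-one
Conditions: NaOMe (25% in MeOH, 10 equiv), CuBr (0.4 equiv), DMF, 110 °C; 1 M HCl
Reagents that add atoms: sodium methoxide, [Na+].[O-]C
Why: copper-catalysed Ullmann-type methanolysis of both aryl bromides, a reaction established on 6,8-dibromo-5,7-dihydroxyflavones, in which the ring A bis-phenoxide formed under the conditions should protect the pyranone ring against methoxide.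

**Step 7**
Reactants: 11 3-(benzyloxy)-2-[2,5-bis(benzyloxy)phenyl]-5,7-dihydroxy-6,8-dimethoxy-4H-chromen-4-one
Product: 12 3-(benzyloxy)-2-[2,5-bis(benzyloxy)phenyl]-5-hydroxy-6,7,8-trimethoxy-4H-chromen-4-one
Conditions: MeI (1.2 equiv), K2CO3 (1.5 equiv), acetone, 45 °C
Reagents that add atoms: iodomethane, CI
Why: Williamson methylation that should be selective for the 7-hydroxyl, because the 5-hydroxyl is tied up in a hydrogen bond to the C4 carbonyl and is much less acidic and nucleophilic.

**Step 8**
Reactants: 12 3-(benzyloxy)-2-[2,5-bis(benzyloxy)phenyl]-5-hydroxy-6,7,8-trimethoxy-4H-chromen-4-one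
Product: 13 2-(2,5-dihydroxyphenyl)-3,5-dihydroxy-6,7,8-trimethoxy-4H-chromen-4-one
Conditions: H2 (1 atm), 10% Pd/C, EtOAc–MeOH, rt, under exclusion of air on work-up
Reagents that add atoms: none
Why: catalytic hydrogenolysis should cleave the three benzyl ethers (3-O, 2′-O, 5′-O) while the aryl methyl ethers and the chromenone core stay inert under these conditions.

**Compound list**
1 | 4-hydroxy-6-methyl-2H-pyran-2-one (triacetic acid lactone) | Cc1cc(O)cc(=O)o1 | starting material
2 | methyl 2-(benzyloxy)acetate | COC(=O)COCc1ccccc1 | starting material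
3 | 6-[3-(benzyloxy)-2-oxopropyl]-4-hydroxy-2H-pyran-2-one | O=C(Cc1cc(O)cc(=O)o1)COCc1ccccc1 | intermediate
4 | methyl 2,5-dihydroxybenzoate | COC(=O)c1cc(O)ccc1O | starting material
5 | methyl 2,5-bis(benzyloxy)benzoate | COC(=O)c1cc(OCc2ccccc2)ccc1OCc1ccccc1 | intermediate
6 | 6-{3-(benzyloxy)-4-[2,5-bis(benzyloxy)phenyl]-2,4-dioxobutyl}-4-hydroxy-2H-pyran-2-one (racemic) | O=c1cc(O)cc(CC(=O)C(OCc2ccccc2)C(=O)c2cc(OCc3ccccc3)ccc2OCc2ccccc2)o1 | intermediate
7 | methyl 8-(benzyloxy)-9-[2,5-bis(benzyloxy)phenyl]-3,5,7,9-tetraoxononanoate (racemic, formed as its magnesium chelate) | COC(=O)CC(=O)CC(=O)CC(=O)C(OCc1ccccc1)C(=O)c1cc(OCc2ccccc2)ccc1OCc1ccccc1 | intermediate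
8 | 2-(benzyloxy)-1-[2,5-bis(benzyloxy)phenyl]-3-(2,4,6-trihydroxyphenyl)propane-1,3-dione (racemic) | O=C(c1c(O)cc(O)cc1O)C(OCc1ccccc1)C(=O)c1cc(OCc2ccccc2)ccc1OCc1ccccc1 | intermediate
9 | 3-(benzyloxy)-2-[2,5-bis(benzyloxy)phenyl]-5,7-dihydroxy-4H-chromen-4-one | O=c1c(OCc2ccccc2)c(-c2cc(OCc3ccccc3)ccc2OCc2ccccc2)oc2cc(O)cc(O)c12 | intermediate
10 | 3-(benzyloxy)-2-[2,5-bis(benzyloxy)phenyl]-6,8-dibromo-5,7-dihydroxy-4H-chromen-4-one | O=c1c(OCc2ccccc2)c(-c2cc(OCc3ccccc3)ccc2OCc2ccccc2)oc2c(Br)c(O)c(Br)c(O)c12 | intermediate
11 | 3-(benzyloxy)-2-[2,5-bis(benzyloxy)phenyl]-5,7-dihydroxy-6,8-dimethoxy-4H-chromen-4-one | COc1c(O)c(OC)c2oc(-c3cc(OCc4ccccc4)ccc3OCc3ccccc3)c(OCc3ccccc3)c(=O)c2c1O | intermediate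
12 | 3-(benzyloxy)-2-[2,5-bis(benzyloxy)phenyl]-5-hydroxy-6,7,8-trimethoxy-4H-chromen-4-one | COc1c(OC)c(O)c2c(=O)c(OCc3ccccc3)c(-c3cc(OCc4ccccc4)ccc3OCc3ccccc3)oc2c1OC | intermediate
13 | 2-(2,5-dihydroxyphenyl)-3,5-dihydroxy-6,7,8-trimethoxy-4H-chromen-4-one | COc1c(OC)c(O)c2c(=O)c(O)c(-c3cc(O)ccc3O)oc2c1OC | target

**Step count**
Total: 8 steps. Longest linear sequence: 7 steps (steps 1, 3, 4, 5, 6, 7, 8 from triacetic acid lactone; the branch through step 2 is equally long).

**Steps most likely to fail**

Step 4. Aldol-type ring closures inside the chain, or retro-Claisen cleavage of the aryl β-diketone by methoxide, may outrun the Claisen closure, so that resorcinol-type products or chain fragments form instead of ring A. The fallback sets out from 3 and 5 and comes back at 8. The same Mg(OMe)2 ring transformation is applied one stage earlier to pyranone 3, a plain masked triketo ester with only one reasonable Claisen closure, which should give 2-(benzyloxy)-1-(2,4,6-trihydroxyphenyl)ethanone F1. Ester 5 is saponified (LiOH, THF–H2O) to 2,5-bis(benzyloxy)benzoic acid F2, and oxalyl chloride with catalytic DMF converts this into 2,5-bis(benzyloxy)benzoyl chloride F3. The lithium polyanion of F1 (excess LiN(SiMe3)2, THF, −78 °C) is then C-acylated with F3 at the benzyloxy-bearing carbon to give diketone 8, which the acid stage of step 4 turns into 9. Ring A still arises by the pyranone fold, but the C2–C3 bond is made after it.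

Step 3. Deprotonation at the benzyloxy-bearing carbon may be incomplete, or attack on the hindered ortho-substituted ester may be slow, so that O-acylation or rearrangement of the benzyl ether under strong base takes over. The fallback sets out from 3 and comes back at 6. Commercial 2,5-dihydroxybenzaldehyde is benzylated (BnBr, K2CO3, DMF) to 2,5-bis(benzyloxy)benzaldehyde F4, a far better electrophile than the ester. The trianion of 3 (LiN(iPr)2, THF, −78 °C) is added to it in an aldol reaction to give 6-{3-(benzyloxy)-4-[2,5-bis(benzyloxy)phenyl]-4-hydroxy-2-oxobutyl}-4-hydroxy-2H-pyran-2-one F5 as a diastereomer mixture of no consequence. Oxidation of the secondary alcohol with Dess–Martin periodinane (CH2Cl2, rt) should give the β-diketone 6.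

Step 6. Reductive loss of bromine, incomplete substitution at the two doubly ortho-flanked positions, or opening of the pyranone ring by methoxide at 110 °C may erode the double methoxylation. The fallback sets out from 9 and comes back at 12, so it also replaces steps 5 and 7. Double Duff formylation of ring A (hexamethylenetetramine, AcOH, 110 °C; aqueous HCl) should give 3-(benzyloxy)-2-[2,5-bis(benzyloxy)phenyl]-5,7-dihydroxy-4-oxo-4H-chromene-6,8-dicarbaldehyde F6. Dakin oxidation of both ortho-hydroxy aldehydes (H2O2, aqueous NaOH, 0 °C → rt, under argon) gives 3-(benzyloxy)-2-[2,5-bis(benzyloxy)phenyl]-5,6,7,8-tetrahydroxy-4H-chromen-4-one F7. Methylation with MeI (3.3 equiv) and K2CO3 in acetone should spare the chelated 5-hydroxyl and deliver 12.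

**Further compounds**
F1 | step 4 | 2-(benzyloxy)-1-(2,4,6-trihydroxyphenyl)ethanone | O=C(COCc1ccccc1)c1c(O)cc(O)cc1O
F2 | step 4 | 2,5-bis(benzyloxy)benzoic acid | OC(=O)c1cc(OCc2ccccc2)ccc1OCc1ccccc1
F3 | step 4 | 2,5-bis(benzyloxy)benzoyl chloride | ClC(=O)c1cc(OCc2ccccc2)ccc1OCc1ccccc1
F4 | step 3 | 2,5-bis(benzyloxy)benzaldehyde | O=Cc1cc(OCc2ccccc2)ccc1OCc1ccccc1
F5 | step 3 | 6-{3-(benzyloxy)-4-[2,5-bis(benzyloxy)phenyl]-4-hydroxy-2-oxobutyl}-4-hydroxy-2H-pyran-2-one (mixture of racemic diastereomers) | O=c1cc(O)cc(CC(=O)C(OCc2ccccc2)C(O)c2cc(OCc3ccccc3)ccc2OCc2ccccc2)o1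
F6 | step 6 | 3-(benzyloxy)-2-[2,5-bis(benzyloxy)phenyl]-5,7-dihydroxy-4-oxo-4H-chromene-6,8-dicarbaldehyde | O=Cc1c(O)c(C=O)c2oc(-c3cc(OCc4ccccc4)ccc3OCc3ccccc3)c(OCc3ccccc3)c(=O)c2c1O
F7 | step 6 | 3-(benzyloxy)-2-[2,5-bis(benzyloxy)phenyl]-5,6,7,8-tetrahydroxy-4H-chromen-4-one | Oc1c(O)c(O)c2oc(-c3cc(OCc4ccccc4)ccc3OCc3ccccc3)c(OCc3ccccc3)c(=O)c2c1O
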